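The route disconnects two adjacent bonds of ring B, C4'–O and C5'–C(=O)Et, back to a C4'–C5' aryne and propanoic acid. Ring B carries its free C4' phenol directly beside the C5' propanoyl ketone, and C5' is itself ortho to the C6' oxygen. This ortho-hydroxyaryl ketone flanked by an alkoxy group is what O-attack of a carboxylate on an alkoxy-substituted aryne, followed by acyl migration, delivers. One fluoride-triggered operation therefore sets both groups without Lewis acid. The precursor is the assembled diarylmethane with ring A complete, four phenols benzylated, and ring B bearing trimethylsilyl at C5' and triflate at C4'. Hydrogenolysis finishes the synthesis.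

Key step: step 13

Remark: ring A is numbered C1 (butanoyl-bearing carbon) to C6 and ring B C1' (bridge-bearing carbon) to C6'; the target has no stereocentre, so no step has to control configuration.

Step 1
Reactants: 1 2-methylphloroglucinol
Product: 3 2,4,6-trihydroxy-3-methylbenzaldehyde, via aryl iminium chloride 2 (not isolated)
Conditions: POCl3, DMF, EtOAc, 0 °C → rt; then H2O, 60 °C
Reagents that add atoms: N,N-dimethylformamide, CN(C)C=O; water, O
Why: Vilsmeier–Haack formylation of a phloroglucinol, in which the two open ring carbons of 1 are equivalent, so a single aldehyde should form and the iminium group deactivates the ring against a second attack.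

Step 2
Reactants: 3 2,4,6-trihydroxy-3-methylbenzaldehyde
Product: 4 4-(allyloxy)-2,6-dihydroxy-3-methylbenzaldehyde
Conditions: allyl bromide (1.05 equiv), KHCO3, DMF, rt
Reagents that add atoms: allyl bromide, C=CCBr
Why: Williamson etherification under weak base, which should alkylate only the 4-hydroxyl because it is para to the formyl group (the most acidic one) and the only hydroxyl not held in a hydrogen bond to the carbonyl oxygen.

Step 3
Reactants: 4 4-(allyloxy)-2,6-dihydroxy-3-methylbenzaldehyde
Product: 5 4-(allyloxy)-2,6-bis(benzyloxy)-3-methylbenzaldehyde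
Conditions: BnBr (2.6 equiv), K2CO3, DMF, 60 °C
Reagents that add atoms: benzyl bromide, BrCc1ccccc1
Why: Williamson etherification with carbonate in warm DMF, forcing enough to alkylate the two chelated ortho-hydroxyls while the allyl ether and the aldehyde are inert.

Step 4
Reactants: 5 4-(allyloxy)-2,6-bis(benzyloxy)-3-methylbenzaldehyde
Product: 6 4-(allyloxy)-2,6-bis(benzyloxy)-3-bromo-5-methylbenzaldehyde
Conditions: NBS (1.05 equiv), MeCN, 0 °C → rt, dark
Reagents that add atoms: N-bromosuccinimide, O=C1CCC(=O)N1Br
Why: electrophilic aromatic bromination at the only unsubstituted ring carbon, which is activated by three alkoxy groups and should react far faster than the isolated allyl double bond in a non-nucleophilic solvent.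

Step 5
Reactants: 6 4-(allyloxy)-2,6-bis(benzyloxy)-3-bromo-5-methylbenzaldehyde
Product: 7 [4-(allyloxy)-2,6-bis(benzyloxy)-3-bromo-5-methylphenyl]methanol
Conditions: NaBH4, THF/MeOH, 0 °C
Reagents that add atoms: none
Why: borohydride reduction of an aromatic aldehyde to the benzylic alcohol, carried out while O4' is still allylated so that no para-hydroxybenzyl alcohol able to form a quinone methide can arise; the aryl bromide and the ethers are inert.

Step 6
Reactants: 7 [4-(allyloxy)-2,6-bis(benzyloxy)-3-bromo-5-methylphenyl]methanol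
Product: 8 1-(allyloxy)-3,5-bis(benzyloxy)-2-bromo-4-(methoxymethyl)-6-methylbenzene
Conditions: NaH, MeI, THF, 0 °C → rt
Reagents that add atoms: iodomethane, CI
Why: Williamson methylation of the primary alkoxide, which masks the benzylic oxygen as an ether that tolerates palladium, organolithium and triflic anhydride and later serves as the leaving group for the ring union.

Step 7
Reactants: 8 1-(allyloxy)-3,5-bis(benzyloxy)-2-bromo-4-(methoxymethyl)-6-methylbenzene
Product: 9 3,5-bis(benzyloxy)-2-bromo-4-(methoxymethyl)-6-methylphenol
Conditions: Pd(PPh3)4 (3 mol %), morpholine, THF, rt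
Reagents that add atoms: none
Why: Tsuji–Trost deallylation, in which zerovalent palladium ionises the aryl allyl ether to a π-allyl complex that morpholine captures, while the hindered, electron-rich aryl bromide should not undergo oxidative addition at room temperature and the benzyl and methyl ethers are untouched.

Step 8
Reactants: 9 3,5-bis(benzyloxy)-2-bromo-4-(methoxymethyl)-6-methylphenol
Product: 12 3,5-bis(benzyloxy)-4-(methoxymethyl)-6-methyl-2-(trimethylsilyl)phenyl trifluoromethanesulfonate, via aryl trimethylsilyl ether 10 (not isolated), via lithium silylphenoxide 11 (not isolated)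
Conditions: HMDS, THF, 70 °C, then evaporate; n-BuLi, THF, −78 °C; Tf2O, −78 → 0 °C
Reagents that add atoms: hexamethyldisilazane, C[Si](C)(C)N[Si](C)(C)C; trifluoromethanesulfonic anhydride, O=S(=O)(OS(=O)(=O)C(F)(F)F)C(F)(F)F
Why: O-silylation, bromine–lithium exchange and retro-Brook rearrangement (1,3 shift of silicon from oxygen to the adjacent aryllithium carbon) followed by O-triflation of the lithium phenoxide, the standard entry to ortho-silylaryl triflates; exchange at −78 °C should outrun deprotonation of the benzylic ethers.

Step 9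
Reactants: 1 2-methylphloroglucinol, 13 butyryl chloride
Product: 14 1-(2,4,6-trihydroxy-3-methylphenyl)butan-1-one
Conditions: AlCl3, PhNO2, 0 → 60 °C; then ice, aq. HCl
Reagents that add atoms: none
Why: Friedel–Crafts acylation of a phloroglucinol, in which both open ring carbons of 1 are equivalent and the first acyl group, chelated by AlCl3, deactivates the ring against a second acylation.

Step 10
Reactants: 14 1-(2,4,6-trihydroxy-3-methylphenyl)butan-1-one
Product: 15 1-(2,6-dihydroxy-4-methoxy-3-methylphenyl)butan-1-one
Conditions: Me2SO4 (1.0 equiv), K2CO3 (1.0 equiv), acetone, 0 °C → rt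
Reagents that add atoms: dimethyl sulfate, COS(=O)(=O)OC
Why: Williamson O-methylation with one equivalent of reagent, expected to be selective for the 4-hydroxyl because it is para to the ketone, the most acidic, and not hydrogen-bonded to the carbonyl, which gives the 2,6-dihydroxy-4-methoxy pattern of ring A.

Step 11
Reactants: 15 1-(2,6-dihydroxy-4-methoxy-3-methylphenyl)butan-1-one
Product: 16 1-[2,6-bis(benzyloxy)-4-methoxy-3-methylphenyl]butan-1-one
Conditions: BnBr (3 equiv), K2CO3, n-Bu4NI (cat.), DMF, 70 °C
Reagents that add atoms: benzyl bromide, BrCc1ccccc1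
Why: Williamson etherification under forcing conditions that should benzylate both chelated ortho-hydroxyls, carbonate in a dipolar aprotic solvent favouring O- over C-alkylation, and done here before any silyl triflate is present.

Step 12
Reactants: 12 3,5-bis(benzyloxy)-4-(methoxymethyl)-6-methyl-2-(trimethylsilyl)phenyl trifluoromethanesulfonate, 16 1-[2,6-bis(benzyloxy)-4-methoxy-3-methylphenyl]butan-1-one
Product: 17 3,5-bis(benzyloxy)-4-{[2,4-bis(benzyloxy)-3-butanoyl-6-methoxy-5-methylphenyl]methyl}-6-methyl-2-(trimethylsilyl)phenyl trifluoromethanesulfonate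
Conditions: TMSOTf (1.2 equiv), 2,6-di-tert-butyl-4-methylpyridine (1.5 equiv), 16 (1.5 equiv), CH2Cl2, −40 → 0 °C; aq. NaHCO3
Reagents that add atoms: none
Why: Friedel–Crafts benzylation in which TMSOTf silylates the benzylic methoxy group of 12 and releases a 2,6-dialkoxybenzyl cation that attacks C5, the only unsubstituted carbon of the trialkoxy-activated ring A of 16, while the hindered pyridine takes up the proton so that no free triflic acid can cleave the C5' silyl group or the new diarylmethane.

Step 13
Reactants: 17 3,5-bis(benzyloxy)-4-{[2,4-bis(benzyloxy)-3-butanoyl-6-methoxy-5-methylphenyl]methyl}-6-methyl-2-(trimethylsilyl)phenyl trifluoromethanesulfonate, 18 propanoic acid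
Product: 21 tetrabenzyl ether of the target bearing a free C4' hydroxyl, via caesium propanoate 19 (not isolated), via ring B aryne 20 (not isolated)
Conditions: 18 (4 equiv), Cs2CO3 (2 equiv), MeOH, rt, evaporate and dry under vacuum; then 17, CsF (3 equiv), THF, 125 °C, sealed tube; aq. HCl work-up
Reagents that add atoms: none
Why: Fluoride attacks silicon at C5' and triflate leaves from C4', giving the C4'–C5' aryne 20; propanoate oxygen adds at C4', and the resulting C5' aryl anion attacks the carbonyl of the aryl ester just formed, passing through a four-membered alkoxide that opens to the ortho-propanoyl phenoxide, so the C4'–O and C5'–C(=O) bonds form with no ring closed and no stereocentre created. The closest known reaction is the insertion of arynes from ortho-silylaryl triflates into the C–O bond of carboxylic acids to give ortho-hydroxyaryl ketones, applied here to a fully substituted aryne. The step needs oxygen to enter at C4' and not C5', and the benzyloxy group on C6' should secure this: its inductive pull distorts the aryne and stabilises negative charge on the adjacent C5', so the nucleophile enters at the remote C4' although that carbon has a methyl neighbour. The step also needs acyl transfer to beat protonation of the aryl anion, which is favoured by the pre-dried salt EtCO2Cs with no free acid, an aprotic solvent, high temperature and the intramolecular nature of the transfer, which should outrun proton abstraction from the butanoyl α-CH2 of ring A. Every other phenol is a benzyl ether, so no O–H competes for the aryne, and the absence of Lewis acid spares the diarylmethane bridge.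

Step 14
Reactants: 21 tetrabenzyl ether of the target bearing a free C4' hydroxyl
Product: 22 1-{2,6-dihydroxy-4-methoxy-3-methyl-5-[(2,4,6-trihydroxy-3-methyl-5-propanoylphenyl)methyl]phenyl}butan-1-one
Conditions: H2 (1 atm), Pd/C (10 wt %), EtOAc, rt
Reagents that add atoms: none
Why: catalytic hydrogenolysis of the four aryl benzyl ethers under neutral conditions, which should leave the two aryl ketones, the methyl ether and the diarylmethane untouched and release the target.

Compound list
1 | 2-methylphloroglucinol (2-methylbenzene-1,3,5-triol) | Cc1c(O)cc(O)cc1O | starting material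
2 | N-[(2,4,6-trihydroxy-3-methylphenyl)methylidene]-N-methylmethanaminium chloride (aryl iminium chloride) | C[N+](C)=Cc1c(O)c(C)c(O)cc1O.[Cl-] | intermediate
3 | 2,4,6-trihydroxy-3-methylbenzaldehyde | O=Cc1c(O)c(C)c(O)cc1O | intermediate
4 | 4-(allyloxy)-2,6-dihydroxy-3-methylbenzaldehyde | O=Cc1c(O)c(C)c(OCC=C)cc1O | intermediate
5 | 4-(allyloxy)-2,6-bis(benzyloxy)-3-methylbenzaldehyde | O=Cc1c(OCc2ccccc2)c(C)c(OCC=C)cc1OCc1ccccc1 | intermediate
6 | 4-(allyloxy)-2,6-bis(benzyloxy)-3-bromo-5-methylbenzaldehyde | O=Cc1c(OCc2ccccc2)c(C)c(OCC=C)c(Br)c1OCc1ccccc1 | intermediate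
7 | [4-(allyloxy)-2,6-bis(benzyloxy)-3-bromo-5-methylphenyl]methanol | OCc1c(OCc2ccccc2)c(C)c(OCC=C)c(Br)c1OCc1ccccc1 | intermediate
8 | 1-(allyloxy)-3,5-bis(benzyloxy)-2-bromo-4-(methoxymethyl)-6-methylbenzene | COCc1c(OCc2ccccc2)c(C)c(OCC=C)c(Br)c1OCc1ccccc1 | intermediate
9 | 3,5-bis(benzyloxy)-2-bromo-4-(methoxymethyl)-6-methylphenol | COCc1c(OCc2ccccc2)c(C)c(O)c(Br)c1OCc1ccccc1 | intermediate
10 | [3,5-bis(benzyloxy)-2-bromo-4-(methoxymethyl)-6-methylphenoxy]trimethylsilane (aryl trimethylsilyl ether) | COCc1c(OCc2ccccc2)c(C)c(O[Si](C)(C)C)c(Br)c1OCc1ccccc1 | intermediate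
11 | lithium 3,5-bis(benzyloxy)-4-(methoxymethyl)-6-methyl-2-(trimethylsilyl)phenoxide (lithium silylphenoxide) | [Li+].COCc1c(OCc2ccccc2)c(C)c([O-])c([Si](C)(C)C)c1OCc1ccccc1 | intermediate
12 | 3,5-bis(benzyloxy)-4-(methoxymethyl)-6-methyl-2-(trimethylsilyl)phenyl trifluoromethanesulfonate | COCc1c(OCc2ccccc2)c(C)c(OS(=O)(=O)C(F)(F)F)c([Si](C)(C)C)c1OCc1ccccc1 | intermediate
13 | butyryl chloride | CCCC(Cl)=O | starting material
14 | 1-(2,4,6-trihydroxy-3-methylphenyl)butan-1-one | CCCC(=O)c1c(O)c(C)c(O)cc1O | intermediate
15 | 1-(2,6-dihydroxy-4-methoxy-3-methylphenyl)butan-1-one | CCCC(=O)c1c(O)c(C)c(OC)cc1O | intermediate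
16 | 1-[2,6-bis(benzyloxy)-4-methoxy-3-methylphenyl]butan-1-one | CCCC(=O)c1c(OCc2ccccc2)c(C)c(OC)cc1OCc1ccccc1 | intermediate
17 | 3,5-bis(benzyloxy)-4-{[2,4-bis(benzyloxy)-3-butanoyl-6-methoxy-5-methylphenyl]methyl}-6-methyl-2-(trimethylsilyl)phenyl trifluoromethanesulfonate (aryne precursor) | CCCC(=O)c1c(OCc2ccccc2)c(C)c(OC)c(Cc2c(OCc3ccccc3)c(C)c(OS(=O)(=O)C(F)(F)F)c([Si](C)(C)C)c2OCc2ccccc2)c1OCc1ccccc1 | intermediate
18 | propanoic acid | CCC(=O)O | starting material
19 | caesium propanoate | [Cs+].CCC(=O)[O-] | intermediate
20 | ring B aryne: 17 with the C4'–C5' bond as a formal triple bond in place of triflate and silyl | CCCC(=O)c1c(OCc2ccccc2)c(C)c(OC)c(CC2=C(OCc3ccccc3)C#CC(C)=C2OCc2ccccc2)c1OCc1ccccc1 | intermediate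
21 | 1-[2,6-bis(benzyloxy)-3-{[2,6-bis(benzyloxy)-4-hydroxy-3-methyl-5-propanoylphenyl]methyl}-4-methoxy-5-methylphenyl]butan-1-one (tetrabenzyl ether of the target with free C4' hydroxyl) | CCCC(=O)c1c(OCc2ccccc2)c(C)c(OC)c(Cc2c(OCc3ccccc3)c(C)c(O)c(C(=O)CC)c2OCc2ccccc2)c1OCc1ccccc1 | intermediate
22 | 1-{2,6-dihydroxy-4-methoxy-3-methyl-5-[(2,4,6-trihydroxy-3-methyl-5-propanoylphenyl)methyl]phenyl}butan-1-one | CCCC(=O)c1c(O)c(C)c(OC)c(Cc2c(O)c(C)c(O)c(C(=O)CC)c2O)c1O | target

Total step count: 14. Longest linear sequence: 11 steps (steps 1 to 8, then 12, 13 and 14); steps 9 to 11 form the ring A branch.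

Steps most likely to fail

Step 13. The crowded aryne may be protonated at C5' before the acyl group migrates, or carboxylate addition may be slow or poorly oriented next to the C3' methyl. The fallback brings in the propanoyl group by organolithium chemistry before the rings are joined; it sets out from 9 and returns at 22. Benzylation of 9 (BnBr, K2CO3, DMF) would give 1,3,5-tris(benzyloxy)-2-bromo-4-(methoxymethyl)-6-methylbenzene F1. Bromine–lithium exchange (n-BuLi, THF, −78 °C) and acylation of the aryllithium with N-methoxy-N-methylpropanamide would give 1-[2,4,6-tris(benzyloxy)-3-(methoxymethyl)-5-methylphenyl]propan-1-one F2. The TMSOTf-mediated Friedel–Crafts union with 16, as in step 12, would give the pentabenzyl ether of the target, 1-[2,6-bis(benzyloxy)-4-methoxy-3-methyl-5-{[2,4,6-tris(benzyloxy)-3-methyl-5-propanoylphenyl]methyl}phenyl]butan-1-one F3, and hydrogenolysis over Pd/C would deliver 22.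

Step 12. The benzylic cation from 12 may not be captured by the congested, acyl-bearing ring of 16, so that it reverts to the ether, or the C5' silyl group may be lost by ipso protonation if acid builds up. The fallback changes the nucleophile to the unprotected acylphloroglucinol and moves the benzylation after the coupling; it sets out from 12 (with 15) and returns at 17. Diphenol 15 is far more nucleophilic at C5, and stirring it with 12 in HFIP containing TsOH·H2O (2 mol %) at rt would give 3,5-bis(benzyloxy)-4-[(3-butanoyl-2,4-dihydroxy-6-methoxy-5-methylphenyl)methyl]-6-methyl-2-(trimethylsilyl)phenyl trifluoromethanesulfonate F4. A double Mitsunobu etherification (BnOH, PPh3, DIAD, THF), which uses neither base nor fluoride and so cannot trigger the silyl triflate, would then give 17.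

Step 8. Oxygen-to-carbon silyl migration at the flanked C5' position may be incomplete, lithiation of a benzylic ether may compete, or triflation of the congested lithium phenoxide may be sluggish. The fallback delivers silicon intermolecularly while O4' is still allylated and triflates an isolated phenol; it sets out from 8 and returns at 12. Bromine–lithium exchange on 8 (n-BuLi, THF, −78 °C) and quenching with TMSCl would give [2-(allyloxy)-4,6-bis(benzyloxy)-5-(methoxymethyl)-3-methylphenyl]trimethylsilane F5. Deallylation with Pd(PPh3)4 and morpholine would give 3,5-bis(benzyloxy)-4-(methoxymethyl)-6-methyl-2-(trimethylsilyl)phenol F6, and Tf2O with pyridine in CH2Cl2 at 0 °C would give 12.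

Further compounds
F1 | step 13 | 1,3,5-tris(benzyloxy)-2-bromo-4-(methoxymethyl)-6-methylbenzene | COCc1c(OCc2ccccc2)c(C)c(OCc2ccccc2)c(Br)c1OCc1ccccc1
F2 | step 13 | 1-[2,4,6-tris(benzyloxy)-3-(methoxymethyl)-5-methylphenyl]propan-1-one | COCc1c(OCc2ccccc2)c(C)c(OCc2ccccc2)c(C(=O)CC)c1OCc1ccccc1
F3 | step 13 | 1-[2,6-bis(benzyloxy)-4-methoxy-3-methyl-5-{[2,4,6-tris(benzyloxy)-3-methyl-5-propanoylphenyl]methyl}phenyl]butan-1-one | CCCC(=O)c1c(OCc2ccccc2)c(C)c(OC)c(Cc2c(OCc3ccccc3)c(C)c(OCc3ccccc3)c(C(=O)CC)c2OCc2ccccc2)c1OCc1ccccc1
F4 | step 12 | 3,5-bis(benzyloxy)-4-[(3-butanoyl-2,4-dihydroxy-6-methoxy-5-methylphenyl)methyl]-6-methyl-2-(trimethylsilyl)phenyl trifluoromethanesulfonate | CCCC(=O)c1c(O)c(C)c(OC)c(Cc2c(OCc3ccccc3)c(C)c(OS(=O)(=O)C(F)(F)F)c([Si](C)(C)C)c2OCc2ccccc2)c1O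
F5 | step 8 | [2-(allyloxy)-4,6-bis(benzyloxy)-5-(methoxymethyl)-3-methylphenyl]trimethylsilane | COCc1c(OCc2ccccc2)c(C)c(OCC=C)c([Si](C)(C)C)c1OCc1ccccc1
F6 | step 8 | 3,5-bis(benzyloxy)-4-(methoxymethyl)-6-methyl-2-(trimethylsilyl)phenol | COCc1c(OCc2ccccc2)c(C)c(O)c([Si](C)(C)C)c1OCc1ccccc1
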